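The data are calculated on assumed constants, noise included.

Leave the flask closed. The balance below counts on nothing leaving.

| flask | substrate | remark | time |
|---|---|---|---|
| green | 1 M | the very flask that is asked about, followed so far |  |
| flask | 1.0 M |  | 15 d |

- green (time / d: target / %, over-reaction product / %, substrate / %): 0.333: 7.2, 2.3, 30.3; 0.833: 10.4, 10.8, 26.8; 1.67: 9.8, 26.6, 20.9; 2.50: 7.7, 40.3, 16.6; 4.00: 5.4, 61.0, 11.1; 5.00: 3.9, 69.5, 8.6; 6.00: 2.1, 76.7, 6.9

(each reading ± 0.5 percentage points)

- steps under discussion: substrate <-> intermediate A; substrate <-> intermediate B; substrate <-> intermediate C; intermediate A -> target; target -> over-reaction product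

- share of target in target plus over-reaction product at 80 min
- share of target in target plus over-reaction product at 15 d

At 6.00 d the flask holds 76.7 % over-reaction product, 2.1 % target and 6.9 % substrate. The unread 14.3 % sits elsewhere. Don't wait for target to build up.

Product forms from target, at k[target]. Divide the product gained from 0.833 d to 6.00 d by the area under target:

k = 1.99 /d

Let [rest] be everything not yet product. Read its decay from 2.50 d to 6.00 d:

λ = 0.269 /d

What leaves [rest] enters product, so λ[rest] = k[target]:

[target]/[rest] = λ/k = 0.135

Call this the tail fraction, a quasi-steady state: target's time constant is shorter than the decay's.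

At 15 d:

[rest] = 2.07 %, share = 0.286 %

At 80 min, target rising linearly gives 94.8 %. Target rising with the square of time gives 96.4 %.

The forecast gives 95 % and 0.3 %: “The late phase is a single slow exponential”.

The flask gives 96.0 % at 80 min and 0.298 % at 15 d.

    substrate ⇌ intermediate A (K = 0.340, k = 0.190 /h)
    substrate ⇌ intermediate B (K = 0.640, k = 0.330 /h)
    substrate ⇌ intermediate C (K = 1.10, k = 0.300 /h)
    intermediate A → target (k = 0.120 /h)
    target → over-reaction product (k = 0.0810 /h)

In this flask the half-life of target by its step to over-reaction product alone is 0.36 d, short against 15 d, and at that time target is made at 0.863 of the rate at which it is used, while target over everything not yet product stands at 0.137 against the tail fraction 0.135. The neighbour flask charged with 1.7 M stands at 0.137 at 15 d, with a share of 0.298 %.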